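**Strategy**

The dihydropyran ring of the chroman is cut into acetone and a four-atom arene unit. O1 and C2 with both methyl groups are acetone, C3 is the methyl carbon of an aryl methyl ketone (temporary C4 carbonyl), and C8a is a C–F carbon activated by this ortho ketone and the para C6 ester. One operation (lithium enolate aldol addition to acetone, then intramolecular SNAr by the new tertiary alkoxide) joins C2 to C3 and O1 to C8a. The C4 ketone then becomes the C3–C4 alkene for Jacobsen epoxidation (3R). The C6 ester becomes the benzylic bromide that alkylates an isotetronate at its fully substituted carbon under chiral phase-transfer control.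

Key step: step 1

**Remarks**

- Chroman atoms are numbered O1, C2, C3, C4, C4a, C5–C8, C8a; atoms of the lactone are called "furanone C2" and so on.
- Assumption: methyl 3-acetyl-4-fluorobenzoate is taken as a catalogue building block.
- Assumption: the facial sense of the phase-transfer catalyst on the enolate of step 9 has no direct precedent. The route is written for whichever salt, cinchonidine- or cinchonine-derived, makes the 2R epimer dominate.

**Route**

Step 1
Reactants: 1 methyl 3-acetyl-4-fluorobenzoate; 2 acetone
Product: 5 methyl 2,2-dimethyl-4-oxochroman-6-carboxylate, via lithium enolate 3 (not isolated), via lithium aldolate 4 (not isolated)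
Conditions: LDA (1.05 equiv), THF, −78 °C; 2 (1.5 equiv), −78 °C; then DMPU, −78 → 25 °C
Reagents that add atoms: none
Why: Kinetic deprotonation of the methyl ketone gives enolate 3, which adds to acetone (directed crossed aldol addition) to give the tertiary aldolate 4; on warming, its alkoxide attacks C8a, which the ortho ketone and the para ester activate, and fluoride leaves through a Meisenheimer intermediate (addition–elimination SNAr). The closest known reaction types are the lithium-enolate aldol addition to ketones and the intramolecular SNAr etherification of 2-fluoroaryl ketones, run here in tandem as the oxygen-transposed counterpart of the Kabbe chromanone synthesis. The dihydropyranone ring closes by six-membered attack of O1 on the arene carbon (formally 6-exo-trig). No stereocentre is formed. The step needs ring closure to outrun retro-aldol cleavage of 4 and needs enolisation only at the acetyl group; the doubly activated C–F bond with irreversible loss of fluoride should secure the first, and the absence of any other acidic C–H in 1 secures the second.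

Step 2
Reactants: 5 methyl 2,2-dimethyl-4-oxochroman-6-carboxylate
Product: 6 racemic methyl 4-hydroxy-2,2-dimethylchroman-6-carboxylate
Conditions: NaBH4, MeOH, 0 °C
Reagents that add atoms: none
Why: Borohydride reduction of the aryl ketone (chemoselective over the methyl ester) gives the benzylic alcohol, whose C4 configuration is irrelevant because the centre is removed in step 3.

Step 3
Reactants: 6 racemic methyl 4-hydroxy-2,2-dimethylchroman-6-carboxylate
Product: 7 methyl 2,2-dimethyl-2H-chromene-6-carboxylate
Conditions: TsOH·H2O (5 mol%), toluene, reflux, Dean–Stark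
Reagents that add atoms: none
Why: Acid-catalysed E1 dehydration through the C4 benzylic cation, which the ortho ring oxygen stabilises, should give the conjugated 2H-chromene, the quaternary C2 leaving C3 as the only site of proton loss.

Step 4
Reactants: 7 methyl 2,2-dimethyl-2H-chromene-6-carboxylate
Product: 8 methyl (3R,4R)-3,4-epoxy-2,2-dimethylchroman-6-carboxylate
Conditions: (R,R)-[N,N'-bis(3,5-di-tert-butylsalicylidene)-1,2-cyclohexanediaminato]manganese chloride (trivalent manganese, 4 mol%), aq. NaOCl (pH 11.3), 4-phenylpyridine N-oxide (20 mol%), CH2Cl2, 0 °C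
Reagents that add atoms: sodium hypochlorite, [Na+].[O-]Cl
Why: Jacobsen epoxidation, for which cis-configured, arene-conjugated 2,2-dimethylchromenes are a favoured substrate class; the (R,R)-salen complex should deliver oxygen to the face that gives the 3R,4R epoxide, so C3 is set by catalyst control.

Step 5
Reactants: 8 methyl (3R,4R)-3,4-epoxy-2,2-dimethylchroman-6-carboxylate
Product: 9 (3R)-6-(hydroxymethyl)-2,2-dimethylchroman-3-ol
Conditions: LiAlH4 (2 equiv), THF, 0 → 25 °C; aqueous work-up
Reagents that add atoms: none
Why: Hydride reduction: SN2 attack of hydride at the benzylic, less hindered C4 opens the epoxide without touching the C3–O bond (3R retained), and the same reagent reduces the methyl ester to the primary benzylic alcohol.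

Step 6
Reactants: 9 (3R)-6-(hydroxymethyl)-2,2-dimethylchroman-3-ol
Product: 10 (3R)-6-(bromomethyl)-2,2-dimethylchroman-3-ol
Conditions: CBr4 (1.1 equiv), PPh3 (1.1 equiv), CH2Cl2, 0 °C; used without storage
Reagents that add atoms: carbon tetrabromide, BrC(Br)(Br)Br
Why: Appel bromination, which should convert the primary benzylic alcohol much faster than the secondary alcohol shielded by the quaternary C2.

Step 7
Reactants: 11 4-hydroxyphenylpyruvic acid; 12 methyl glyoxylate
Product: 14 racemic methyl 4-hydroxy-3-(4-hydroxyphenyl)-5-oxo-2,5-dihydrofuran-2-carboxylate, via aldol adduct 13 (not isolated)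
Conditions: Et3N (2.2 equiv), 12 (2 equiv), THF, 0 → 25 °C; then 2 M HCl, 25 °C
Reagents that add atoms: none
Why: Aldol addition of the enolised arylpyruvate to the highly electrophilic glyoxylate followed by acid-promoted lactonisation of the gamma-hydroxy alpha-keto acid (classical isotetronic acid synthesis); the furanone C2 centre is formed racemic and is erased by deprotonation in step 9.

Step 8
Reactants: 14 racemic methyl 4-hydroxy-3-(4-hydroxyphenyl)-5-oxo-2,5-dihydrofuran-2-carboxylate
Product: 15 racemic methyl 4-(benzyloxy)-3-[4-(benzyloxy)phenyl]-5-oxo-2,5-dihydrofuran-2-carboxylate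
Conditions: BnBr (2.05 equiv), K2CO3 (2.2 equiv), acetone, 25 °C
Reagents that add atoms: benzyl bromide, BrCc1ccccc1
Why: Williamson O-alkylation of the two acidic hydroxyl groups (enol and phenol) with a mild carbonate base; keeping benzyl bromide near two equivalents should avoid C-benzylation at the less acidic furanone C2–H.

Step 9
Reactants: 15 racemic methyl 4-(benzyloxy)-3-[4-(benzyloxy)phenyl]-5-oxo-2,5-dihydrofuran-2-carboxylate; 10 (3R)-6-(bromomethyl)-2,2-dimethylchroman-3-ol
Product: 16 methyl (2R)-4-(benzyloxy)-3-[4-(benzyloxy)phenyl]-2-{[(3R)-3-hydroxy-2,2-dimethylchroman-6-yl]methyl}-5-oxo-2,5-dihydrofuran-2-carboxylate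
Conditions: O-allyl-N-(9-anthracenylmethyl)cinchonidinium or -cinchoninium bromide (10 mol%; the pseudoenantiomer that gives 2R), Cs2CO3 (1.5 equiv), toluene, −20 °C
Reagents that add atoms: none
Why: Asymmetric phase-transfer alkylation: deprotonation at furanone C2 gives an ester-stabilised 2-furanolate that should be benzylated at C2 (restoring the conjugated butenolide, whereas C4 is blocked by the benzyloxy and aryl groups) by the reactive 4-alkoxybenzyl bromide inside the chiral ammonium ion pair, which sets the quaternary 2R centre by catalyst control, the hindered free alcohol of 10 not being deprotonated by carbonate.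

Step 10
Reactants: 16 methyl (2R)-4-(benzyloxy)-3-[4-(benzyloxy)phenyl]-2-{[(3R)-3-hydroxy-2,2-dimethylchroman-6-yl]methyl}-5-oxo-2,5-dihydrofuran-2-carboxylate
Product: 17 methyl (2R)-4-hydroxy-3-(4-hydroxyphenyl)-2-{[(3R)-3-hydroxy-2,2-dimethylchroman-6-yl]methyl}-5-oxo-2,5-dihydrofuran-2-carboxylate
Conditions: H2 (1 atm), 10% Pd/C, EtOAc, 25 °C
Reagents that add atoms: none
Why: Catalytic hydrogenolysis of the aryl benzyl ether and the enol benzyl ether; the tetrasubstituted lactone alkene, the ester, the chroman and both stereocentres should be untouched.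

**Compound list**

1 | methyl 3-acetyl-4-fluorobenzoate | COC(=O)c1ccc(F)c(C(C)=O)c1 | starting material
2 | acetone | CC(C)=O | starting material
3 | lithium 1-[2-fluoro-5-(methoxycarbonyl)phenyl]ethenolate (lithium enolate) | COC(=O)c1ccc(F)c(C(=C)[O-])c1.[Li+] | intermediate (not isolated)
4 | lithium 4-[2-fluoro-5-(methoxycarbonyl)phenyl]-2-methyl-4-oxobutan-2-olate (lithium aldolate) | COC(=O)c1ccc(F)c(C(=O)CC(C)(C)[O-])c1.[Li+] | intermediate (not isolated)
5 | methyl 2,2-dimethyl-4-oxochroman-6-carboxylate | COC(=O)c1ccc2OC(C)(C)CC(=O)c2c1 | intermediate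
6 | racemic methyl 4-hydroxy-2,2-dimethylchroman-6-carboxylate | COC(=O)c1ccc2OC(C)(C)CC(O)c2c1 | intermediate
7 | methyl 2,2-dimethyl-2H-chromene-6-carboxylate | COC(=O)c1ccc2OC(C)(C)C=Cc2c1 | intermediate
8 | methyl (3R,4R)-3,4-epoxy-2,2-dimethylchroman-6-carboxylate | COC(=O)c1ccc2OC(C)(C)[C@@H]3O[C@@H]3c2c1 | intermediate
9 | (3R)-6-(hydroxymethyl)-2,2-dimethylchroman-3-ol | OCc1ccc2c(c1)C[C@@H](O)C(C)(C)O2 | intermediate
10 | (3R)-6-(bromomethyl)-2,2-dimethylchroman-3-ol | BrCc1ccc2c(c1)C[C@@H](O)C(C)(C)O2 | intermediate
11 | 4-hydroxyphenylpyruvic acid | OC(=O)C(=O)Cc1ccc(O)cc1 | starting material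
12 | methyl glyoxylate | COC(=O)C=O | starting material
13 | 4-hydroxy-3-(4-hydroxyphenyl)-5-methoxy-2,5-dioxopentanoic acid (aldol adduct, mixture of stereoisomers) | COC(=O)C(O)C(C(=O)C(O)=O)c1ccc(O)cc1 | intermediate (not isolated)
14 | racemic methyl 4-hydroxy-3-(4-hydroxyphenyl)-5-oxo-2,5-dihydrofuran-2-carboxylate | COC(=O)C1OC(=O)C(O)=C1c1ccc(O)cc1 | intermediate
15 | racemic methyl 4-(benzyloxy)-3-[4-(benzyloxy)phenyl]-5-oxo-2,5-dihydrofuran-2-carboxylate | COC(=O)C1OC(=O)C(OCc2ccccc2)=C1c1ccc(OCc2ccccc2)cc1 | intermediate
16 | methyl (2R)-4-(benzyloxy)-3-[4-(benzyloxy)phenyl]-2-{[(3R)-3-hydroxy-2,2-dimethylchroman-6-yl]methyl}-5-oxo-2,5-dihydrofuran-2-carboxylate | COC(=O)[C@]1(Cc2ccc3c(c2)C[C@@H](O)C(C)(C)O3)OC(=O)C(OCc2ccccc2)=C1c1ccc(OCc2ccccc2)cc1 | intermediate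
17 | methyl (2R)-4-hydroxy-3-(4-hydroxyphenyl)-2-{[(3R)-3-hydroxy-2,2-dimethylchroman-6-yl]methyl}-5-oxo-2,5-dihydrofuran-2-carboxylate | COC(=O)[C@]1(Cc2ccc3c(c2)C[C@@H](O)C(C)(C)O3)OC(=O)C(O)=C1c1ccc(O)cc1 | target

**Step count and risks**

Total step count: 10. Longest linear sequence: 8 steps (steps 1–6, 9, 10); steps 7–8 form the second branch.

Steps most likely to fail:

1. Step 9. The ion pair may discriminate the two faces of the planar furanolate poorly, so that the quaternary centre forms with low selectivity. Fallback: stereocontrol at this centre is given up. Starting from 15 and 10, the alkylation is run without a chiral catalyst (Cs2CO3, DMF, 0 °C). It should give 16 together with its C2 epimer, methyl (2S)-4-(benzyloxy)-3-[4-(benzyloxy)phenyl]-2-{[(3R)-3-hydroxy-2,2-dimethylchroman-6-yl]methyl}-5-oxo-2,5-dihydrofuran-2-carboxylate F1. The two are diastereomers because of the fixed 3R centre and are separated by preparative HPLC on a chiral stationary phase. The route is rejoined at 16.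

2. Step 1. Retro-aldol cleavage of the lithium aldolate may outrun ring closure on warming, returning the enolate to self-condensation. Fallback: starting from 1, the ketone is converted with trimethylsilyl triflate and Et3N into the silyl enol ether methyl 4-fluoro-3-[1-(trimethylsilyloxy)ethenyl]benzoate F2. A Mukaiyama aldol addition to acetone mediated by TiCl4 (CH2Cl2, −78 °C) proceeds through a titanium aldolate that does not revert and gives, after work-up, methyl 4-fluoro-3-(3-hydroxy-3-methylbutanoyl)benzoate F3. The crude hydroxy ketone is closed at once by SNAr with NaH in THF at 0 °C, so both bonds still arise in one telescoped sequence. The route is rejoined at 5.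

3. Step 5. Aluminium species may ionise the epoxide toward the C4 benzylic cation; a hydride shift from C3 would then give the 3-ketone, and its reduction would erode the enantiomeric purity at C3. Fallback: starting from 8, the benzylic C4–O bond is cleaved by hydrogenolysis (H2, 10% Pd/C, EtOAc), which leaves C3 untouched and gives methyl (3R)-3-hydroxy-2,2-dimethylchroman-6-carboxylate F4. The ester is then reduced with LiBH4 in THF. The route is rejoined at 9.

**Further compounds**

F1 | step 9 | methyl (2S)-4-(benzyloxy)-3-[4-(benzyloxy)phenyl]-2-{[(3R)-3-hydroxy-2,2-dimethylchroman-6-yl]methyl}-5-oxo-2,5-dihydrofuran-2-carboxylate | COC(=O)[C@@]1(Cc2ccc3c(c2)C[C@@H](O)C(C)(C)O3)OC(=O)C(OCc2ccccc2)=C1c1ccc(OCc2ccccc2)cc1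
F2 | step 1 | methyl 4-fluoro-3-[1-(trimethylsilyloxy)ethenyl]benzoate | COC(=O)c1ccc(F)c(C(=C)O[Si](C)(C)C)c1
F3 | step 1 | methyl 4-fluoro-3-(3-hydroxy-3-methylbutanoyl)benzoate | COC(=O)c1ccc(F)c(C(=O)CC(C)(C)O)c1
F4 | step 5 | methyl (3R)-3-hydroxy-2,2-dimethylchroman-6-carboxylate | COC(=O)c1ccc2c(c1)C[C@@H](O)C(C)(C)O2
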